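**Retrosynthetic overview**

1. Target 15 is ring A (6-hydroxy-7-methoxycoumarin, O1 to C8a) joined through the C3-O ether to C7' of an umbelliferone unit (ring B). The last disconnections are the O6 acetate and the lactone of A (O1-C2 and C3=C4), the latter by Perkin-Oglialoro condensation of 2,5-dihydroxy-4-methoxybenzaldehyde 7 with (coumarin-7-yloxy)acetic acid 11.
2. The strategy rests on the benzene ring of A (C4a, C5, C6, C7, C8, C8a): oxygens para to each other on C6 and C8a, a methoxy on C7 and the carbon C4 on C4a. This is the pattern that 2-silyloxy-4-methoxyfuran 2 (supplying C8a, C8, C7, C6 and the C6 oxygen) and propynal 4 (supplying C5, C4a, C4) produce.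
3. Key disconnection: C5-C6 and C4a-C8a by [4+2] cycloaddition, then opening of the oxygen bridge at C8a to aromatise. The furan comes from methyl tetronate, the ynal from propargyl alcohol.
4. Acid 11 already holds the C3-O-C7' ether as an O-CH2 bond; it comes from umbelliferone by Williamson alkylation with tert-butyl bromoacetate and acidolysis.
5. Ring order: benzene ring of A (step 3), then pyranone ring of A (step 7); both rings of B are bought with umbelliferone.

Key step: step 3

Remark on the chemistry: after the bridge opens, the silyl group may rest on either of the two para oxygens. Compound 6 is drawn with silicon on the oxygen next to the formyl group; step 4 frees both oxygens, so the route does not depend on this. tert-Butyl bromoacetate is used so that the ester is cleaved by acid and the lactone of umbelliferone never meets hydroxide.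

**Route**

Step 1
Reactants: 1 methyl tetronate (4-methoxyfuran-2(5H)-one)
Product: 2 2-(tert-butyldimethylsilyloxy)-4-methoxyfuran
Conditions: TBSOTf (1.1 equiv), Et3N (1.5 equiv), CH2Cl2, 0 °C to rt, Ar; non-aqueous work-up (pentane, filtration), used directly
Reagents that add atoms: tert-butyldimethylsilyl trifluoromethanesulfonate, CC(C)(C)[Si](C)(C)OS(=O)(=O)C(F)(F)F
Why: Soft enolisation as used to make 2-silyloxyfurans from butenolides: O-silylation of the lactone carbonyl should give a silyloxyfuranium ion that Et3N deprotonates at C5, aromatising to the furan.

Step 2
Reactants: 3 propargyl alcohol (prop-2-yn-1-ol)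
Product: 4 propynal
Conditions: CrO3, H2SO4, H2O, 2-10 °C, reduced pressure with N2 sweep, aldehyde condensed at -78 °C, dried (MgSO4), redistilled and kept cold as a PhMe solution
Reagents that add atoms: none
Why: Chromic acid oxidation of a primary propargylic alcohol, in which the volatile aldehyde is swept out of the oxidant as it forms so that over-oxidation to propiolic acid is limited.

Step 3
Reactants: 2 2-(tert-butyldimethylsilyloxy)-4-methoxyfuran, 4 propynal
Product: 6 2-(tert-butyldimethylsilyloxy)-5-hydroxy-4-methoxybenzaldehyde, via oxanorbornadiene cycloadduct 5 (not isolated)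
Conditions: propynal (1.5 equiv), PhMe, -20 °C to rt, Ar, dark, no Lewis acid
Reagents that add atoms: none
Why: The furan is a doubly donor-substituted diene and propynal an electron-poor alkyne, so a normal-demand, strongly asynchronous Diels-Alder reaction is expected in which furan C5 (the diene terminus with the larger HOMO coefficient, activated by the adjacent methoxy group and through the ring by the silyloxy group) bonds to the unsubstituted beta carbon of the ynal (future C6-C5 bond) and furan C2 closes onto the alpha carbon (future C8a-C4a bond). The six-membered carbocycle is thus closed intermolecularly by [4+2] cycloaddition, the second bond forming by six-membered closure onto the silyloxy-stabilised carbon. In cycloadduct 5 the bridging C-O bond at the ketal bridgehead (future C8a) should ionise to a pentadienyl cation stabilised by the silyloxy group on C8a and the methoxy group on C7, and loss of the proton from the other bridgehead (future C6) aromatises the ring and leaves the former furan oxygen as the free C6 hydroxyl. This is the known conversion of 2-silyloxyfurans and acetylenic dienophiles into hydroquinone monoethers through opening of the 7-oxanorbornadiene. The two bridgehead stereocentres of 5 are racemic and transient and vanish on aromatisation, so no stereocentre has to be controlled. The step needs regioselectivity (formyl next to the silyloxy carbon), which the matched polarisation of diene and ynal secures, and chemoselectivity for cycloaddition over vinylogous Mukaiyama addition to the aldehyde, which the absence of a Lewis acid and the low temperature favour.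

Step 4
Reactants: 6 2-(tert-butyldimethylsilyloxy)-5-hydroxy-4-methoxybenzaldehyde
Product: 7 2,5-dihydroxy-4-methoxybenzaldehyde
Conditions: Bu4NF (1.1 equiv), AcOH (1.2 equiv), THF, 0 °C, Ar; degassed work-up
Reagents that add atoms: none
Why: Fluoride cleavage of an aryl silyl ether, driven by the Si-F bond, with acetic acid buffering the phenoxide so that the electron-rich hydroquinone is not oxidised; either silyl regioisomer gives the same product.

Step 5
Reactants: 8 umbelliferone (7-hydroxy-2H-chromen-2-one), 9 tert-butyl bromoacetate
Product: 10 tert-butyl 2-[(2-oxo-2H-chromen-7-yl)oxy]acetate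
Conditions: K2CO3, acetone, reflux
Reagents that add atoms: none
Why: Williamson ether synthesis, in which the phenoxide of the acidic 7-hydroxyl displaces bromide from the activated alpha-bromo ester by SN2 while the lactone is untouched by carbonate in dry acetone.

Step 6
Reactants: 10 tert-butyl 2-[(2-oxo-2H-chromen-7-yl)oxy]acetate
Product: 11 2-[(2-oxo-2H-chromen-7-yl)oxy]acetic acid
Conditions: CF3CO2H, CH2Cl2, rt
Reagents that add atoms: none
Why: Acidolysis of a tert-butyl ester through the tert-butyl cation with loss of isobutene, under conditions that leave the coumarin lactone and the aryl ether intact.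

Step 7
Reactants: 7 2,5-dihydroxy-4-methoxybenzaldehyde, 11 2-[(2-oxo-2H-chromen-7-yl)oxy]acetic acid
Product: 14 7-methoxy-2-oxo-3-[(2-oxo-2H-chromen-7-yl)oxy]-2H-chromen-6-yl acetate, via acetic (coumarin-7-yloxy)acetic anhydride 12 (not isolated), via 4-acetoxy-2-formyl-5-methoxyphenyl (coumarin-7-yloxy)acetate 13 (not isolated)
Conditions: 11 (1.2 equiv), Ac2O, Et3N, 110 °C, Ar
Reagents that add atoms: acetic anhydride, CC(=O)OC(C)=O
Why: Perkin-Oglialoro coumarin synthesis, in which the mixed anhydride acylates the oxygen ortho to the formyl group, the aryloxy-activated methylene (more acidic than an acetate methyl) undergoes intramolecular aldol condensation onto the aldehyde and dehydrates to the C3=C4 bond, and the remote C5 hydroxyl is acetylated in the same flask.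

Step 8
Reactants: 14 7-methoxy-2-oxo-3-[(2-oxo-2H-chromen-7-yl)oxy]-2H-chromen-6-yl acetate
Product: 15 6-hydroxy-7-methoxy-3-[(2-oxo-2H-chromen-7-yl)oxy]-2H-chromen-2-one (target)
Conditions: aq HCl (3 M), 1,4-dioxane, 70 °C
Reagents that add atoms: none
Why: Acid-catalysed hydrolysis of a phenyl acetate by acyl-oxygen cleavage, chosen because both lactones and the electron-poor 3-aryloxy enol ether are stable to aqueous acid, whereas hydroxide would open the lactones.

**Compound list**

1 | methyl tetronate (4-methoxyfuran-2(5H)-one) | COC1=CC(=O)OC1 | starting material
2 | 2-(tert-butyldimethylsilyloxy)-4-methoxyfuran | COc1coc(O[Si](C)(C)C(C)(C)C)c1 | intermediate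
3 | propargyl alcohol (prop-2-yn-1-ol) | C#CCO | starting material
4 | propynal | C#CC=O | intermediate
5 | 1-(tert-butyldimethylsilyloxy)-5-methoxy-7-oxabicyclo[2.2.1]hepta-2,5-diene-2-carbaldehyde (racemic, not isolated) | O=CC1=CC2OC1(O[Si](C)(C)C(C)(C)C)C=C2OC | intermediate
6 | 2-(tert-butyldimethylsilyloxy)-5-hydroxy-4-methoxybenzaldehyde | COc1cc(O[Si](C)(C)C(C)(C)C)c(C=O)cc1O | intermediate
7 | 2,5-dihydroxy-4-methoxybenzaldehyde | COc1cc(O)c(C=O)cc1O | intermediate
8 | umbelliferone (7-hydroxy-2H-chromen-2-one) | Oc1ccc2ccc(=O)oc2c1 | starting material
9 | tert-butyl bromoacetate | CC(C)(C)OC(=O)CBr | starting material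
10 | tert-butyl 2-[(2-oxo-2H-chromen-7-yl)oxy]acetate | CC(C)(C)OC(=O)COc1ccc2ccc(=O)oc2c1 | intermediate
11 | 2-[(2-oxo-2H-chromen-7-yl)oxy]acetic acid | OC(=O)COc1ccc2ccc(=O)oc2c1 | intermediate
12 | acetic 2-[(2-oxo-2H-chromen-7-yl)oxy]acetic anhydride (not isolated) | CC(=O)OC(=O)COc1ccc2ccc(=O)oc2c1 | intermediate
13 | 4-acetoxy-2-formyl-5-methoxyphenyl 2-[(2-oxo-2H-chromen-7-yl)oxy]acetate (not isolated) | COc1cc(OC(=O)COc2ccc3ccc(=O)oc3c2)c(C=O)cc1OC(C)=O | intermediate
14 | 7-methoxy-2-oxo-3-[(2-oxo-2H-chromen-7-yl)oxy]-2H-chromen-6-yl acetate | COc1cc2oc(=O)c(Oc3ccc4ccc(=O)oc4c3)cc2cc1OC(C)=O | intermediate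
15 | 6-hydroxy-7-methoxy-3-[(2-oxo-2H-chromen-7-yl)oxy]-2H-chromen-2-one | COc1cc2oc(=O)c(Oc3ccc4ccc(=O)oc4c3)cc2cc1O | target

**Step count**

Total steps: 8. Longest linear sequence: 5 steps (steps 1, 3, 4, 7, 8 from methyl tetronate; the propynal branch through step 2 is equally long, and the umbelliferone branch through steps 5 and 6 is shorter).

**Steps most likely to fail**

1. Step 3 (key step). The ynal may polymerise. The first C-C bond may also form without ring closure, by open-chain vinylogous Mukaiyama-Michael addition with silyl transfer, by attack through furan C3, or by 1,2-addition to the aldehyde, so that the carbocycle is never made. The fallback gives up the furan route to ring A and uses the known Elbs persulfate oxidation. No numbered compound is carried into it; in place of compounds 2 and 4 it sets out from commercial 2-hydroxy-4-methoxybenzaldehyde F1. K2S2O8 in cold aqueous KOH (0-20 °C) should hydroxylate para to the phenoxide oxygen to give potassium 5-formyl-4-hydroxy-2-methoxyphenyl sulfate F2. Aqueous HCl at 90 °C should hydrolyse this to compound 7, where the route is rejoined; steps 7 and 8 stay as written.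

2. Step 7. The acetate enolate may condense in competition and give the 3-unsubstituted coumarin, acyl exchange at the chelated oxygen next to the formyl group may be incomplete, and the electron-rich aldehyde may decompose at 110 °C. The fallback sets out from compounds 7 and 11 and removes acetic anhydride from the ring-forming event. The non-chelated hydroxyl of 7 is acetylated selectively (Ac2O, 1.0 equiv, pyridine, CH2Cl2, -20 °C) to give 5-acetoxy-2-hydroxy-4-methoxybenzaldehyde F3. Acid 11 is converted with (COCl)2 and catalytic DMF in CH2Cl2 into (coumarin-7-yloxy)acetyl chloride F4. F3 and F4 with Et3N in CH2Cl2 at 0 °C should give ester 13, now isolated, and DBU in MeCN at rt should close it by intramolecular aldol condensation and dehydration. The fallback comes back to the route at compound 14.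

3. Step 4. The free hydroquinone aldehyde may be oxidised by air to the quinone under fluoride and during work-up, and this polar diphenol may be lost in aqueous extraction. The fallback sets out from compound 6 and never frees the hydroquinone. The open hydroxyl of 6 is acetylated (Ac2O, pyridine, DMAP, CH2Cl2, rt) to give 5-acetoxy-2-(tert-butyldimethylsilyloxy)-4-methoxybenzaldehyde F5. HF·pyridine in THF at 0 °C should remove silicon and give the monophenol 5-acetoxy-2-hydroxy-4-methoxybenzaldehyde F3. F3 is condensed with acid 11 under the conditions of step 7 (Ac2O, Et3N, 110 °C), and the fallback comes back to the route at compound 14. Should the silyl group have moved to the other oxygen, the same sequence still funnels to 14, because every phenol is acetylated or exchanged in hot acetic anhydride.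

**Further compounds**

F1 | step 3 | 2-hydroxy-4-methoxybenzaldehyde | COc1ccc(C=O)c(O)c1
F2 | step 3 | potassium 5-formyl-4-hydroxy-2-methoxyphenyl sulfate | COc1cc(O)c(C=O)cc1OS(=O)(=O)[O-].[K+]
F3 | step 7 | 5-acetoxy-2-hydroxy-4-methoxybenzaldehyde | COc1cc(O)c(C=O)cc1OC(C)=O
F4 | step 7 | 2-[(2-oxo-2H-chromen-7-yl)oxy]acetyl chloride | ClC(=O)COc1ccc2ccc(=O)oc2c1
F5 | step 4 | 5-acetoxy-2-(tert-butyldimethylsilyloxy)-4-methoxybenzaldehyde | COc1cc(O[Si](C)(C)C(C)(C)C)c(C=O)cc1OC(C)=O
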